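**Plan**

- Ring letters: A is the 4-methoxyphenyl ring on the stereocenter, B the central 2,6-dimethoxyaryl ring, C the 4-hydroxy-2-methoxyphenyl ring, D the 4-hydroxyphenyl ring of the styryl arm.
- Cuts, in retrosynthetic order: the stilbene C=C between rings B and D (olefination); the aromaticity of ring B, taken back to a cyclohexane-1,3-dione, with a ketone restored at the benzylic carbon of ring C; the bond from the stereogenic CH to ring B (Michael addition); the Cα=Cβ bond of a chalcone (aldol condensation).
- Enabling feature: the stereogenic CH is bonded to the ring B carbon lying between the two C–OMe carbons, which is C2 of a cyclohexane-1,3-dione and its only nucleophilic carbon. The styryl-bearing carbon para to it is C5 of that dione, bought with a CO2Me handle. The CH(ring A)–CH2–C(ring C) chain is a chalcone skeleton with the CH as β-carbon.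
- Forward: no ring is built. The chalcone is made by condensation, ring B is attached as the saturated dione and then aromatised, the ketone is taken to CH2 and the ester to CHO, and the ring D arm is joined last by olefination and desilylation.
- Stereochemistry: the single (S) stereocenter comes from catalyst-controlled attack on the Si face of the chalcone β-carbon in the Michael step and is secured once ring B is aromatic. The E alkene comes from the Horner–Wadsworth–Emmons step.

Key step: step 4

Assumption: the quinidine-derived squaramide is taken to be the pseudoenantiomer that delivers Si-face attack; the sense is to be confirmed on the adduct, and the quinine-derived pseudoenantiomer would be used in the same way if it proved to be the reverse.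

**Route**

Step 1
Reactants: 1 2,4-dihydroxyacetophenone
Product: 2 4-benzyloxy-2-hydroxyacetophenone
Conditions: BnBr (1.05 equiv), K2CO3, acetone, reflux
Reagents that add atoms: benzyl bromide, BrCc1ccccc1
Why: Williamson ether synthesis: the 2-OH is held in a hydrogen bond to the acetyl carbonyl and is the weaker nucleophile, so one equivalent of benzyl bromide with K2CO3 should alkylate only the free 4-OH.

Step 2
Reactants: 2 4-benzyloxy-2-hydroxyacetophenone
Product: 3 4-benzyloxy-2-methoxyacetophenone
Conditions: MeI, K2CO3, DMF, 50 °C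
Reagents that add atoms: iodomethane, CI
Why: Williamson methylation of the remaining, chelated phenol, which needs the more polar solvent and gentle heating but meets no competing nucleophile (the methyl ketone is not deprotonated by K2CO3).

Step 3
Reactants: 3 4-benzyloxy-2-methoxyacetophenone; 4 4-methoxybenzaldehyde
Product: 5 (E)-1-[4-(benzyloxy)-2-methoxyphenyl]-3-(4-methoxyphenyl)prop-2-en-1-one
Conditions: KOH (aq., 0.5 equiv), EtOH, 0 °C to rt
Reagents that add atoms: none
Why: Claisen–Schmidt (crossed aldol) condensation of a methyl ketone with a non-enolisable aldehyde, in which E1cB loss of water from the aldol gives the conjugated enone as its more stable E isomer and the benzyl and methyl ethers are inert to hydroxide.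

Step 4
Reactants: 5 (E)-1-[4-(benzyloxy)-2-methoxyphenyl]-3-(4-methoxyphenyl)prop-2-en-1-one; 6 methyl 3,5-dioxocyclohexane-1-carboxylate
Product: 7 methyl 4-[(1R)-3-[4-(benzyloxy)-2-methoxyphenyl]-1-(4-methoxyphenyl)-3-oxopropyl]-3,5-dioxocyclohexane-1-carboxylate (drawn as the triketo form, in which the descriptor is R only because the ring carbon ranks below ring A; the spatial arrangement is that of the target)
Conditions: 6 (1.5 equiv), 9-amino(9-deoxy)epi-quinidine-derived 3,5-bis(trifluoromethyl)phenyl squaramide (10 mol %), CH2Cl2 (1 M), 25 °C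
Reagents that add atoms: none
Why: The quinuclidine nitrogen of the bifunctional catalyst deprotonates the acidic dione 6 while the two squaramide N–H bonds bind the chalcone carbonyl, so the ion-paired enolate attacks the β-carbon through its C2 and the ketone enolate formed is protonated to give the enolised 2-substituted dione. The closest known reaction type is the organocatalytic enantioselective Michael addition of cyclic 1,3-diones and 4-hydroxycoumarins to enones (warfarin-type additions) with cinchona-derived amine, thiourea and squaramide catalysts. No ring is closed, since ring B arrives intact as the saturated dione and only the bond from the future stereocenter to its C2 is formed. The new stereocenter is controlled by the catalyst alone, which must direct attack to the Si face of the β-carbon of the E-chalcone (the substrate has no control element of its own), and the pseudoenantiomeric catalyst reverses the sense. C- over O-alkylation follows from the soft, doubly stabilised enolate whose only carbon nucleophilic site is C2, and because the CO2Me group sits on the symmetry element of the dione there is no regiochemical question, the ring epimers and enol or hemiketal forms of 7 all converging on aromatisation. The electron-rich chalcone is a slow acceptor, so the reaction is run concentrated with excess dione and 7 is taken on without delay to avoid retro-Michael erosion.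

Step 5
Reactants: 7 Michael adduct (tautomer mixture)
Product: 8 methyl 4-[(1S)-3-[4-(benzyloxy)-2-methoxyphenyl]-1-(4-methoxyphenyl)-3-oxopropyl]-3-methoxy-5-oxocyclohex-3-ene-1-carboxylate (both epimers at ring C1)
Conditions: TMSCHN2 (2 M in hexanes), toluene/MeOH 4:1, 0 °C
Reagents that add atoms: trimethylsilyldiazomethane, C[Si](C)(C)C=[N+]=[N-]
Why: O-Methylation of a vinylogous acid by diazomethane released from the silyl reagent in methanol: only the acidic dione enol protonates the diazoalkane, so the aryl ketone and the ester are left alone, any hemiketal is drained through the open enol, and the vinylogous ester formed can neither close onto the aryl ketone nor depart as a dione enolate in a retro-Michael reaction.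

Step 6
Reactants: 8 vinylogous ester (both ring epimers)
Product: 11 methyl 4-[(1S)-3-[4-(benzyloxy)-2-methoxyphenyl]-1-(4-methoxyphenyl)-3-oxopropyl]-3,5-dimethoxybenzoate, via dienol ether 9 (not isolated), via allylic iodide 10 (not isolated)
Conditions: I2 (2.2 equiv), MeOH, reflux; aq. Na2S2O3 work-up
Reagents that add atoms: methanol, CO
Why: Iodine–methanol oxidative aromatisation, a known route from cyclohexenones and cyclohexane-1,3-diones to aryl methyl ethers: HI formed in the flask catalyses exchange of the ring ketone for a methyl enol ether (dienol ether 9), iodine adds at the diene terminus to give iodide 10, and loss of HI across the C–H next to the ester gives the benzoate, while the stereocenter carries no acidic hydrogen in any of these species and should pass unchanged.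

Step 7
Reactants: 11 aromatised keto ester
Product: 14 methyl 4-[(1S)-3-(4-hydroxy-2-methoxyphenyl)-1-(4-methoxyphenyl)propyl]-3,5-dimethoxybenzoate, via phenolic ketone 12 (not isolated), via benzylic alcohol 13 (not isolated)
Conditions: H2 (3 atm), 10% Pd/C, EtOAc/AcOH 1:1, HClO4 (cat.), rt to 40 °C
Reagents that add atoms: none
Why: Catalytic hydrogenolysis: the O-benzyl group is cleaved first, and the electron-rich aryl ketone is then hydrogenated to the benzylic alcohol whose C–O bond, activated by the para-hydroxy and ortho-methoxy groups and by the acid, is hydrogenolysed to CH2, whereas the methyl ester, the aryl methyl ethers and the diarylmethine C–H bond are not touched.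

Step 8
Reactants: 14 phenol ester
Product: 15 methyl 4-[(1S)-3-[4-(tert-butyldimethylsilyloxy)-2-methoxyphenyl]-1-(4-methoxyphenyl)propyl]-3,5-dimethoxybenzoate
Conditions: TBSCl, imidazole, DMF, rt
Reagents that add atoms: tert-butyldimethylsilyl chloride, CC(C)(C)[Si](C)(C)Cl
Why: Silyl ether formation at the only free hydroxyl (imidazole-mediated silylation), which masks the phenol through the hydride reduction and the basic olefination and comes off together with the second silyl group at the end.

Step 9
Reactants: 15 silyl-protected ester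
Product: 16 [4-[(1S)-3-[4-(tert-butyldimethylsilyloxy)-2-methoxyphenyl]-1-(4-methoxyphenyl)propyl]-3,5-dimethoxyphenyl]methanol
Conditions: i-Bu2AlH (2.5 equiv), CH2Cl2, −78 °C to 0 °C; aq. KNaC4H4O6 work-up
Reagents that add atoms: none
Why: Hydride reduction of the unhindered aryl ester to the benzylic alcohol with i-Bu2AlH, which at low temperature leaves the aryl silyl ether and the methyl ethers intact.

Step 10
Reactants: 16 benzylic alcohol
Product: 17 4-[(1S)-3-[4-(tert-butyldimethylsilyloxy)-2-methoxyphenyl]-1-(4-methoxyphenyl)propyl]-3,5-dimethoxybenzaldehyde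
Conditions: activated MnO2 (excess), CH2Cl2, rt
Reagents that add atoms: none
Why: Selective oxidation of a benzylic alcohol by activated MnO2, which stops at the aldehyde and does not affect the silyl ether or the benzylic methine.

Step 11
Reactants: 18 4-hydroxybenzaldehyde
Product: 19 4-(tert-butyldimethylsilyloxy)benzaldehyde
Conditions: TBSCl, imidazole, DMF, rt
Reagents that add atoms: tert-butyldimethylsilyl chloride, CC(C)(C)[Si](C)(C)Cl
Why: Silyl ether formation at the phenol, chosen so that both phenols of the final stilbene carry the same fluoride-labile group.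

Step 12
Reactants: 19 4-(tert-butyldimethylsilyloxy)benzaldehyde
Product: 20 [4-(tert-butyldimethylsilyloxy)phenyl]methanol
Conditions: NaBH4, THF/MeOH, 0 °C
Reagents that add atoms: none
Why: Borohydride reduction of the aldehyde to the benzylic alcohol at 0 °C, conditions under which the aryl silyl ether is retained.

Step 13
Reactants: 20 [4-(tert-butyldimethylsilyloxy)phenyl]methanol
Product: 21 4-(tert-butyldimethylsilyloxy)benzyl bromide
Conditions: CBr4, PPh3, CH2Cl2, 0 °C; used crude
Reagents that add atoms: carbon tetrabromide, BrC(Br)(Br)Br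
Why: Appel bromination, which converts the benzylic alcohol into the bromide under neutral conditions that spare the acid-sensitive silyloxybenzyl system.

Step 14
Reactants: 21 4-(tert-butyldimethylsilyloxy)benzyl bromide
Product: 22 diethyl [4-(tert-butyldimethylsilyloxy)benzyl]phosphonate
Conditions: P(OEt)3 (neat), 120 °C
Reagents that add atoms: triethyl phosphite, CCOP(OCC)OCC
Why: Michaelis–Arbuzov reaction: the reactive benzylic bromide alkylates the phosphite and bromide dealkylates the phosphonium ion, the volatile bromoethane leaving the hot mixture.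

Step 15
Reactants: 17 aldehyde; 22 diethyl [4-(tert-butyldimethylsilyloxy)benzyl]phosphonate
Product: 23 bis(tert-butyldimethylsilyl) ether of the target, (E)-stilbene with (S) stereocenter
Conditions: 22, NaH, THF, 0 °C; then 17, 0 °C to rt
Reagents that add atoms: none
Why: Horner–Wadsworth–Emmons olefination: the benzylic phosphonate carbanion adds reversibly to the non-enolisable aldehyde and elimination of diethyl phosphate from the favoured adduct gives the E-stilbene, with the aryl silyl ethers and the non-acidic stereocenter unaffected.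

Step 16
Reactants: 23 bis-silyl ether
Product: 24 4-[(E)-2-[4-[(1S)-3-(4-hydroxy-2-methoxyphenyl)-1-(4-methoxyphenyl)propyl]-3,5-dimethoxyphenyl]ethenyl]phenol (CNP0182684.1)
Conditions: TBAF (2.5 equiv), AcOH (2.5 equiv), THF, 0 °C to rt
Reagents that add atoms: none
Why: Fluoride desilylation driven by the strong Si–F bond removes both aryl silyl ethers, and the acetic acid buffer keeps the liberated phenols protonated so that the electron-rich stilbene is neither oxidised nor isomerised.

**Compound list**

1 | 2,4-dihydroxyacetophenone | CC(=O)c1ccc(O)cc1O | starting material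
2 | 4-benzyloxy-2-hydroxyacetophenone | CC(=O)c1ccc(OCc2ccccc2)cc1O | intermediate
3 | 4-benzyloxy-2-methoxyacetophenone | CC(=O)c1ccc(OCc2ccccc2)cc1OC | intermediate
4 | 4-methoxybenzaldehyde | COc1ccc(C=O)cc1 | starting material
5 | (E)-1-[4-(benzyloxy)-2-methoxyphenyl]-3-(4-methoxyphenyl)prop-2-en-1-one | COc1ccc(/C=C/C(=O)c2ccc(OCc3ccccc3)cc2OC)cc1 | intermediate
6 | methyl 3,5-dioxocyclohexane-1-carboxylate | COC(=O)C1CC(=O)CC(=O)C1 | starting material
7 | methyl 4-[(1R)-3-[4-(benzyloxy)-2-methoxyphenyl]-1-(4-methoxyphenyl)-3-oxopropyl]-3,5-dioxocyclohexane-1-carboxylate (triketo form; ring epimers and enol or hemiketal forms) | COc1ccc([C@H](CC(=O)c2ccc(OCc3ccccc3)cc2OC)C2C(=O)CC(C(=O)OC)CC2=O)cc1 | intermediate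
8 | methyl 4-[(1S)-3-[4-(benzyloxy)-2-methoxyphenyl]-1-(4-methoxyphenyl)-3-oxopropyl]-3-methoxy-5-oxocyclohex-3-ene-1-carboxylate (both ring C1 epimers) | COc1ccc([C@H](CC(=O)c2ccc(OCc3ccccc3)cc2OC)C2=C(OC)CC(C(=O)OC)CC2=O)cc1 | intermediate
9 | dienol ether, methyl 4-[(1S)-3-[4-(benzyloxy)-2-methoxyphenyl]-1-(4-methoxyphenyl)-3-oxopropyl]-3,5-dimethoxycyclohexa-2,4-diene-1-carboxylate (not isolated, step 6) | COc1ccc([C@H](CC(=O)c2ccc(OCc3ccccc3)cc2OC)C2=C(OC)CC(C(=O)OC)C=C2OC)cc1 | intermediate
10 | allylic iodide, methyl 4-[(1S)-3-[4-(benzyloxy)-2-methoxyphenyl]-1-(4-methoxyphenyl)-3-oxopropyl]-2-iodo-3,5-dimethoxycyclohexa-3,5-diene-1-carboxylate (not isolated, step 6) | COc1ccc([C@H](CC(=O)c2ccc(OCc3ccccc3)cc2OC)C2=C(OC)C(I)C(C(=O)OC)C=C2OC)cc1 | intermediate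
11 | methyl 4-[(1S)-3-[4-(benzyloxy)-2-methoxyphenyl]-1-(4-methoxyphenyl)-3-oxopropyl]-3,5-dimethoxybenzoate | COc1ccc([C@H](CC(=O)c2ccc(OCc3ccccc3)cc2OC)c2c(OC)cc(C(=O)OC)cc2OC)cc1 | intermediate
12 | phenolic ketone, methyl 4-[(1S)-3-(4-hydroxy-2-methoxyphenyl)-1-(4-methoxyphenyl)-3-oxopropyl]-3,5-dimethoxybenzoate (not isolated, step 7) | COc1ccc([C@H](CC(=O)c2ccc(O)cc2OC)c2c(OC)cc(C(=O)OC)cc2OC)cc1 | intermediate
13 | benzylic alcohol, methyl 4-[(1S)-3-hydroxy-3-(4-hydroxy-2-methoxyphenyl)-1-(4-methoxyphenyl)propyl]-3,5-dimethoxybenzoate (carbinol epimers; not isolated, step 7) | COc1ccc([C@H](CC(O)c2ccc(O)cc2OC)c2c(OC)cc(C(=O)OC)cc2OC)cc1 | intermediate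
14 | methyl 4-[(1S)-3-(4-hydroxy-2-methoxyphenyl)-1-(4-methoxyphenyl)propyl]-3,5-dimethoxybenzoate | COc1ccc([C@H](CCc2ccc(O)cc2OC)c2c(OC)cc(C(=O)OC)cc2OC)cc1 | intermediate
15 | methyl 4-[(1S)-3-[4-(tert-butyldimethylsilyloxy)-2-methoxyphenyl]-1-(4-methoxyphenyl)propyl]-3,5-dimethoxybenzoate | COc1ccc([C@H](CCc2ccc(O[Si](C)(C)C(C)(C)C)cc2OC)c2c(OC)cc(C(=O)OC)cc2OC)cc1 | intermediate
16 | [4-[(1S)-3-[4-(tert-butyldimethylsilyloxy)-2-methoxyphenyl]-1-(4-methoxyphenyl)propyl]-3,5-dimethoxyphenyl]methanol | COc1ccc([C@H](CCc2ccc(O[Si](C)(C)C(C)(C)C)cc2OC)c2c(OC)cc(CO)cc2OC)cc1 | intermediate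
17 | 4-[(1S)-3-[4-(tert-butyldimethylsilyloxy)-2-methoxyphenyl]-1-(4-methoxyphenyl)propyl]-3,5-dimethoxybenzaldehyde | COc1ccc([C@H](CCc2ccc(O[Si](C)(C)C(C)(C)C)cc2OC)c2c(OC)cc(C=O)cc2OC)cc1 | intermediate
18 | 4-hydroxybenzaldehyde | O=Cc1ccc(O)cc1 | starting material
19 | 4-(tert-butyldimethylsilyloxy)benzaldehyde | O=Cc1ccc(O[Si](C)(C)C(C)(C)C)cc1 | intermediate
20 | [4-(tert-butyldimethylsilyloxy)phenyl]methanol | OCc1ccc(O[Si](C)(C)C(C)(C)C)cc1 | intermediate
21 | 4-(tert-butyldimethylsilyloxy)benzyl bromide | BrCc1ccc(O[Si](C)(C)C(C)(C)C)cc1 | intermediate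
22 | diethyl [4-(tert-butyldimethylsilyloxy)benzyl]phosphonate | CCOP(=O)(Cc1ccc(O[Si](C)(C)C(C)(C)C)cc1)OCC | intermediate
23 | bis(tert-butyldimethylsilyl) ether of the target, (E)-stilbene, (S) | COc1ccc([C@H](CCc2ccc(O[Si](C)(C)C(C)(C)C)cc2OC)c2c(OC)cc(/C=C/c3ccc(O[Si](C)(C)C(C)(C)C)cc3)cc2OC)cc1 | intermediate
24 | 4-[(E)-2-[4-[(1S)-3-(4-hydroxy-2-methoxyphenyl)-1-(4-methoxyphenyl)propyl]-3,5-dimethoxyphenyl]ethenyl]phenol (CNP0182684.1) | COc1ccc([C@H](CCc2ccc(O)cc2OC)c2c(OC)cc(/C=C/c3ccc(O)cc3)cc2OC)cc1 | target

**Count**

Total step count: 16.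
Longest linear sequence: 12 steps (steps 1 to 10, then 15 and 16, from 2,4-dihydroxyacetophenone); the phosphonate arm takes 4 steps before it joins.

**Steps most likely to fail**

Step 4. The electron-rich chalcone may react too slowly, the addition may reverse under the basic catalyst and erode the enantiomeric purity, or facial selectivity may be insufficient. The fallback sets out from acetophenone 3 and comes back at keto ester 11, leaving out steps 3 to 6. Compound 3 would be condensed (NaOMe, MeOH, rt, Claisen–Schmidt) with methyl 4-formyl-3,5-dimethoxybenzoate F1 (if not bought, reachable from commercial methyl 4-bromo-3,5-dimethoxybenzoate by bromine–magnesium exchange with i-PrMgCl·LiCl and a DMF quench). This should give methyl 4-[(E)-3-[4-(benzyloxy)-2-methoxyphenyl]-3-oxoprop-1-enyl]-3,5-dimethoxybenzoate F2, in which ring B is already aromatic. A rhodium-catalysed asymmetric 1,4-addition of 4-methoxyphenylboronic acid (Hayashi–Miyaura reaction; Rh(acac)(C2H4)2 with the enantiomer of BINAP that gives the S configuration, dioxane/H2O, 100 °C) would then set the stereocenter by ligand control and give 11 directly.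

Step 6. The acid formed may promote ring closure of the enone oxygen onto the aryl ketone, etherification of the second ring oxygen may stay incomplete, or iodination may occur next to the aryl ketone. The fallback sets out from vinylogous ester 8 and comes back at 11. Palladium-catalysed aerobic dehydrogenation of the cyclohexenone (Pd(OCOCF3)2, 2-(dimethylamino)pyridine, TsOH, O2, DMSO, 80 °C) should give methyl 4-[(1S)-3-[4-(benzyloxy)-2-methoxyphenyl]-1-(4-methoxyphenyl)-3-oxopropyl]-3-hydroxy-5-methoxybenzoate F3. This phenol would be methylated at once (MeI, K2CO3, acetone, reflux) to 11; the same methylation would converge any monomethyl ether formed in step 6.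

Step 7. The reduction may stall at the benzylic alcohol, or the benzylic cation formed under acid may be captured by an ortho methoxy oxygen of ring B with loss of methyl and closure of a pyran ring. The fallback sets out from 11 and comes back at phenol 14, and avoids a free benzylic cation. Ketone 11 would be converted (TsNHNH2, EtOH, AcOH cat., reflux) into methyl 4-[(1S)-3-[4-(benzyloxy)-2-methoxyphenyl]-1-(4-methoxyphenyl)-3-(tosylhydrazono)propyl]-3,5-dimethoxybenzoate F4. Reduction of the tosylhydrazone (catecholborane, CHCl3, 0 °C; then NaOAc·3H2O, reflux) should give methyl 4-[(1S)-3-[4-(benzyloxy)-2-methoxyphenyl]-1-(4-methoxyphenyl)propyl]-3,5-dimethoxybenzoate F5. Neutral hydrogenolysis of the benzyl ether (H2, 10% Pd/C, EtOAc, rt) would then give 14.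

**Further compounds**

F1 | step 4 | methyl 4-formyl-3,5-dimethoxybenzoate | COC(=O)c1cc(OC)c(C=O)c(OC)c1
F2 | step 4 | methyl 4-[(E)-3-[4-(benzyloxy)-2-methoxyphenyl]-3-oxoprop-1-enyl]-3,5-dimethoxybenzoate | COC(=O)c1cc(OC)c(/C=C/C(=O)c2ccc(OCc3ccccc3)cc2OC)c(OC)c1
F3 | step 6 | methyl 4-[(1S)-3-[4-(benzyloxy)-2-methoxyphenyl]-1-(4-methoxyphenyl)-3-oxopropyl]-3-hydroxy-5-methoxybenzoate | COc1ccc([C@H](CC(=O)c2ccc(OCc3ccccc3)cc2OC)c2c(O)cc(C(=O)OC)cc2OC)cc1
F4 | step 7 | methyl 4-[(1S)-3-[4-(benzyloxy)-2-methoxyphenyl]-1-(4-methoxyphenyl)-3-(tosylhydrazono)propyl]-3,5-dimethoxybenzoate | COc1ccc([C@H](CC(=NNS(=O)(=O)c2ccc(C)cc2)c2ccc(OCc3ccccc3)cc2OC)c2c(OC)cc(C(=O)OC)cc2OC)cc1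
F5 | step 7 | methyl 4-[(1S)-3-[4-(benzyloxy)-2-methoxyphenyl]-1-(4-methoxyphenyl)propyl]-3,5-dimethoxybenzoate | COc1ccc([C@H](CCc2ccc(OCc3ccccc3)cc2OC)c2c(OC)cc(C(=O)OC)cc2OC)cc1
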